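I start from a leftover: b, the part of the charged nucleophile still unbound when a flask ends. I want to show that the share asked for can be read from it while nucleophile is spent on making target and none comes back.

all flasks: nucleophile 0.440 M; time 30 min

| charge | electrophile | free base | temperature | remark |
|---|---|---|---|---|
| larch | 0.40 M (in portions, 2, over 25 min) | 0.440 M | 25 °C | first portion at the start, last at 25 min |
| elm | 0.40 M | 0.440 M | 25 °C | everything together at the start |
| maple | 0.40 M | 0.440 M (fed, over 25 min) | 25 °C | all else is in the flask from the start; the feed brings no volume worth counting |
| birch | 0.40 M (fed, over 25 min) | 0.440 M |  | the addition at −15 °C, then warmed to 25 °C; the feed brings no volume worth counting |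

    electrophile + nucleophile ⇌ acid set free + target (K1 = 1.7, k1 = 0.20 M⁻¹ min⁻¹, Ea1 = 49.0 kJ mol⁻¹, ΔH1 = 15.0 kJ mol⁻¹)
    electrophile + acid set free → side product B (k2 = 0.020 M⁻¹ min⁻¹, Ea2 = 81.0 kJ mol⁻¹)
    electrophile + target → side product A (k3 = 0.12 M⁻¹ min⁻¹, Ea3 = 50.0 kJ mol⁻¹)
    acid set free + free base ⇌ salt of the base (K4 = 34 M⁻¹, k4 = 0.18 M⁻¹ min⁻¹, Ea4 = 68.0 kJ mol⁻¹, ΔH4 = −45.0 kJ mol⁻¹)
    nucleophile + acid set free ⇌ protonated nucleophile, settled at all times (K5 = 5700 M⁻¹, ΔH5 = −33.0 kJ mol⁻¹)
    (constants at 25 °C)

- in percentages every species weighs as the electrophile in it: one side product A counts as two
- the constants hold at 25 °C; other temperatures follow from the activation energies and enthalpies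

- the flask with the highest share of target in target plus side product A ("all alike" if they lie within 1.5 percentage points) (larch / elm / maple / birch / all alike)
- share of target in target plus side product A at the end, larch
- share of target in target plus side product A at the end, elm
- share of target in target plus side product A at the end, maple
- share of target in target plus side product A at the end, birch

The electrophile has two exits, and these are the two rates I compare: the making of target, constant 0.20 M⁻¹ min⁻¹ times nucleophile, and the attack on target, constant 0.12 M⁻¹ min⁻¹ times target. Their ratio holds no electrophile, so at one temperature, and while nucleophile is spent on making target and none comes back, a flask's target follows its nucleophile with no clock and no dosing in the relation.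

Each target also costs a second nucleophile, because for the acid set free the balance with the nucleophile weighs 2500 against 15 with the free base. So I carry one number, h, the attack constant over twice the making constant, which is the inverse of twice the selectivity factor: 0.300. The activation energies, 49.0 kJ mol⁻¹ and 50.0 kJ mol⁻¹, are nearly equal, so I keep h in the cold too.

Integrating the ratio over the falling nucleophile, under that same condition, gives the part of the made target that survives. Side product A counts double, which gives the share:

survival = (b^h − b) / ((1 − h)(1 − b))

share = survival / (2 − survival)

For elm, nucleophile falls at twice the making constant times the electrophile. I replace the electrophile curve by a mean of half its charge: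

b = exp(−making constant × charge × time) = 9.07%

survival = 62.2%, share = 45.2%

Maple has the same electrophile and nucleophile, and the free base holds the weak balance, so I give maple the same share. Birch is warm for 5.00 min rather than 30 min, after a cold feed, so I expect it to keep more nucleophile and I name it the highest.

The forecast says birch, with larch 63.5%, elm 38%, maple 37.5% and birch 80%, on the ground that “birch wins because it barely reacts in the cold and has only 5 warm minutes”. For elm my 45.2% stands higher than its 38%.

The highest is birch: larch 63.8%, elm 44.4%, maple 44.4%, birch 79.6%. Elm's unbound nucleophile reads 8.9% at the end, against my 9.07%. Put through h, that reading gives elm a survival of 61.9% and a share of 44.8%. The neighbour of birch with 0.68 M of electrophile ends with 28.3% of its nucleophile, for which h gives a survival of 80.0% and a share of 66.7%, and that flask reads 66.7%.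

(The constants were set for the occasion; the run is a simulation.)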